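The dioxane ring is opened at the aryl–oxygen bond B5–O7. Ring B comes from 5-bromovanillin, whose B3 methoxy, B4 hydroxyl and B5 bromine already encode which dioxane oxygen lies next to the methoxy group: O8 is the phenol oxygen, and bromine marks the site of O7. An Evans syn-aldol between the ring-A aldehyde and the B4-aryloxyacetyl imide sets C7 and C8 together. The key step, a palladium-catalysed intramolecular etherification, then joins the free C7 hydroxyl to B5 in one operation, closing the ring with both centres untouched, so the syn (7R,8R) alcohol becomes the trans dioxane. Its precursor is the syn 1-aryl-2-(2-bromoaryloxy)propanol with B1 as a dioxolane and O9 silylated.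

Key step: step 7

Labels: C7 is the aryl-bearing dioxane carbon, C8 the hydroxymethyl-bearing one, C9 the hydroxymethyl carbon; O7, O8 and O9 are the oxygens on C7, C8 and C9. Ring A is the pendant catechol ring (A1 on C7). Ring B is the fused arene (enal on B1, OMe on B3, O8 on B4, O7 on B5).

Assumption: (4S)-4-benzyl-3-(chloroacetyl)-1,3-oxazolidin-2-one is taken as a purchasable reagent; otherwise it is one N-acylation away from (S)-4-benzyl-1,3-oxazolidin-2-one.

Design of the precursor: O7 and O9 are both β to O8, so either could close a six-membered ring onto B5. O9 is therefore carried as a triisopropylsilyl ether, which should not shift to the C7 alkoxide under base. B1 stays a dioxolane so that ring B has no acceptor para to O8.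

Step 1
Reactants: 1 5-hydroxyvanillin
Product: 2 3-methoxy-4,5-bis(methoxymethoxy)benzaldehyde
Conditions: MOMCl (2.6 equiv), iPr2NEt (3.2 equiv), CH2Cl2, 0 °C to rt
Reagents that add atoms: chloromethyl methyl ether, COCCl
Why: Both phenols are alkylated by the α-chloro ether under amine base (Williamson-type ether formation), giving MOM ethers that tolerate base, hydride and palladium while the aldehyde stays free for step 4.

Step 2
Reactants: 3 5-bromovanillin
Product: 4 2-bromo-4-(1,3-dioxolan-2-yl)-6-methoxyphenol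
Conditions: ethylene glycol (5 equiv), TsOH·H2O (2 mol%), toluene, reflux, Dean–Stark; Et3N quench
Reagents that add atoms: ethylene glycol, OCCO
Why: Acid-catalysed acetalisation with azeotropic removal of water turns the B1 formyl group into a dioxolane that tolerates base, enolate, hydride and palladium chemistry and removes the acceptor para to B4.

Step 3
Reactants: 4 2-bromo-4-(1,3-dioxolan-2-yl)-6-methoxyphenol; 5 (4S)-4-benzyl-3-(chloroacetyl)-1,3-oxazolidin-2-one
Product: 6 (4S)-4-benzyl-3-{[2-bromo-4-(1,3-dioxolan-2-yl)-6-methoxyphenoxy]acetyl}-1,3-oxazolidin-2-one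
Conditions: K2CO3 (1.5 equiv), NaI (10 mol%), acetone, 45 °C
Reagents that add atoms: none
Why: Williamson etherification with Finkelstein activation: the phenoxide of 4 displaces halide from the α-halo imide by SN2, which fixes O8 on B4 next to the B3 methoxy group and should be faster than attack on the imide carbonyl at this temperature.

Step 4
Reactants: 6 (4S)-4-benzyl-3-{[2-bromo-4-(1,3-dioxolan-2-yl)-6-methoxyphenoxy]acetyl}-1,3-oxazolidin-2-one; 2 3-methoxy-4,5-bis(methoxymethoxy)benzaldehyde
Product: 9 syn-aldol imide (4S)-4-benzyl-3-{(2S,3R)-2-[2-bromo-4-(1,3-dioxolan-2-yl)-6-methoxyphenoxy]-3-hydroxy-3-[3-methoxy-4,5-bis(methoxymethoxy)phenyl]propanoyl}-1,3-oxazolidin-2-one, via Z-dibutylboron enolate 7 (not isolated), via dibutylboron aldolate 8 (not isolated)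
Conditions: Bu2BOTf (1.1 equiv), iPr2NEt (1.3 equiv), CH2Cl2, −78 to 0 °C; then 2, −78 to 0 °C; pH 7 buffer, MeOH, 30% H2O2, 0 °C
Reagents that add atoms: none
Why: Evans boron syn-aldol reaction: soft enolisation gives the Z-enolate 7, which adds to 2 through a chair Zimmerman–Traxler transition state on the face away from the benzyl group of the (4S)-auxiliary, so that C7 (R) and C8 (2S in the imide, the same spatial arrangement as 8R once C9 is reduced) are set together in the syn relationship.

Step 5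
Reactants: 9 syn-aldol imide
Product: 10 (1R,2R)-2-[2-bromo-4-(1,3-dioxolan-2-yl)-6-methoxyphenoxy]-1-[3-methoxy-4,5-bis(methoxymethoxy)phenyl]propane-1,3-diol
Conditions: NaBH4 (4 equiv), THF/H2O (4:1), 0 °C to rt
Reagents that add atoms: none
Why: Borohydride reduces the activated exocyclic imide carbonyl (reductive removal of the Evans auxiliary) to the C9 primary alcohol without touching C7, C8, the aryl bromide or the acetals, and the auxiliary is released for recovery.

Step 6
Reactants: 10 (1R,2R)-diol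
Product: 11 (1R,2R)-2-[2-bromo-4-(1,3-dioxolan-2-yl)-6-methoxyphenoxy]-1-[3-methoxy-4,5-bis(methoxymethoxy)phenyl]-3-[(triisopropylsilyl)oxy]propan-1-ol
Conditions: TIPSCl (1.1 equiv), imidazole (2.5 equiv), DMF, 0 °C to rt
Reagents that add atoms: chlorotriisopropylsilane, CC(C)[Si](Cl)(C(C)C)C(C)C
Why: Imidazole-promoted silylation with the bulky chlorosilane is selective for the primary O9 over the hindered benzylic O7, leaving the C7 hydroxyl as the only free nucleophile.

Step 7
Reactants: 11 syn (7R,8R) C7 carbinol with the O8-linked 2-bromoaryl ether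
Product: 12 triisopropyl{[(2R,3R)-6-(1,3-dioxolan-2-yl)-8-methoxy-3-[3-methoxy-4,5-bis(methoxymethoxy)phenyl]-2,3-dihydro-1,4-benzodioxin-2-yl]methoxy}silane (trans ring, 7R,8R)
Conditions: Pd(OAc)2 (5 mol%), racemic 2-(di-tert-butylphosphino)-1,1'-binaphthyl (6 mol%), Cs2CO3 (1.5 equiv), toluene, 80 °C
Reagents that add atoms: none
Why: Pd(OAc)2 is reduced in the flask to a zerovalent palladium–phosphine species that adds oxidatively into the B5–Br bond; Cs2CO3 then exchanges bromide on divalent palladium for the C7 alkoxide, and C–O reductive elimination forms B5–O7 (intramolecular Buchwald–Hartwig etherification, the reaction type known for cyclising 2-(2-bromoaryloxy) secondary alcohols to chiral 1,4-benzodioxanes). The six-membered dioxane ring closes in this reductive elimination from a seven-membered palladium chelate, a 6-exo-type attack of O7 on B5 with B4–O8 already in place. No stereocentre is made: C7 and C8 keep all four bonds, so the syn (7R,8R) pair from step 4 becomes the trans ring directly. The step needs reductive elimination to outrun β-hydride loss from C7–H, which the bulky di-tert-butyl biaryl phosphine should secure. It also needs an unchanged constitution: the B1 dioxolane gives a Smiles shift of ring B from O8 to O7 no driving force, and the triisopropylsilyl group should stay on O9 so that O9 cannot compete for B5. Position control is inherent, since bromine sits only on B5.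

Step 8
Reactants: 12 protected trans-benzodioxane acetal
Product: 13 (2R,3R)-8-methoxy-3-[3-methoxy-4,5-bis(methoxymethoxy)phenyl]-2-{[(triisopropylsilyl)oxy]methyl}-2,3-dihydro-1,4-benzodioxine-6-carbaldehyde
Conditions: PPTS (0.2 equiv), acetone/H2O (10:1), rt to 40 °C
Reagents that add atoms: water, O
Why: Mild acid-catalysed acetal hydrolysis frees the B1 aldehyde, and the aryl MOM ethers and the primary TIPS ether should survive PPTS at this temperature.

Step 9
Reactants: 13 benzodioxane aldehyde; 14 (formylmethylene)triphenylphosphorane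
Product: 15 (E)-3-[(2R,3R)-8-methoxy-3-[3-methoxy-4,5-bis(methoxymethoxy)phenyl]-2-{[(triisopropylsilyl)oxy]methyl}-2,3-dihydro-1,4-benzodioxin-6-yl]prop-2-enal
Conditions: 14 (1.2 equiv), toluene, 85 °C
Reagents that add atoms: none
Why: Wittig olefination with the stabilised formyl ylide extends B1 by two carbons and should give the E-enal selectively under neutral conditions that leave C7 and C8 alone.

Step 10
Reactants: 15 protected E-enal
Product: 16 (E)-3-[(2R,3R)-3-(3,4-dihydroxy-5-methoxyphenyl)-2-(hydroxymethyl)-8-methoxy-2,3-dihydro-1,4-benzodioxin-6-yl]prop-2-enal (target)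
Conditions: 3 M aq HCl/MeOH/THF (1:3:3), 40 °C; then H2O
Reagents that add atoms: none
Why: Acid-catalysed solvolysis cleaves the two aryl methoxymethyl acetals and the primary silyl ether in one operation (methanol takes up the methoxymethyl groups as dimethoxymethane), while the E-enal, the aryl ethers and the trans dioxane should be stable to dilute acid at this temperature.

Compound list
1 | 5-hydroxyvanillin (3,4-dihydroxy-5-methoxybenzaldehyde) | COc1cc(C=O)cc(O)c1O | starting material
2 | 3-methoxy-4,5-bis(methoxymethoxy)benzaldehyde | COc1cc(C=O)cc(OCOC)c1OCOC | intermediate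
3 | 5-bromovanillin (3-bromo-4-hydroxy-5-methoxybenzaldehyde) | COc1cc(C=O)cc(Br)c1O | starting material
4 | 2-bromo-4-(1,3-dioxolan-2-yl)-6-methoxyphenol | COc1cc(C2OCCO2)cc(Br)c1O | intermediate
5 | (4S)-4-benzyl-3-(chloroacetyl)-1,3-oxazolidin-2-one | O=C1OC[C@H](Cc2ccccc2)N1C(=O)CCl | starting material
6 | (4S)-4-benzyl-3-{[2-bromo-4-(1,3-dioxolan-2-yl)-6-methoxyphenoxy]acetyl}-1,3-oxazolidin-2-one | COc1cc(C2OCCO2)cc(Br)c1OCC(=O)N1[C@@H](Cc2ccccc2)COC1=O | intermediate
7 | Z-dibutylboron enolate of 6 (enolate oxygen and aryloxy group cis; formed in the flask) | CCCCB(CCCC)O/C(=C\Oc1c(Br)cc(C2OCCO2)cc1OC)N1[C@@H](Cc2ccccc2)COC1=O | intermediate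
8 | dibutylboron aldolate of 9 (boron on O7; formed in the flask) | COc1cc([C@@H](OB(CCCC)CCCC)[C@H](Oc2c(Br)cc(C3OCCO3)cc2OC)C(=O)N2[C@@H](Cc3ccccc3)COC2=O)cc(OCOC)c1OCOC | intermediate
9 | (4S)-4-benzyl-3-{(2S,3R)-2-[2-bromo-4-(1,3-dioxolan-2-yl)-6-methoxyphenoxy]-3-hydroxy-3-[3-methoxy-4,5-bis(methoxymethoxy)phenyl]propanoyl}-1,3-oxazolidin-2-one | COc1cc([C@@H](O)[C@H](Oc2c(Br)cc(C3OCCO3)cc2OC)C(=O)N2[C@@H](Cc3ccccc3)COC2=O)cc(OCOC)c1OCOC | intermediate
10 | (1R,2R)-2-[2-bromo-4-(1,3-dioxolan-2-yl)-6-methoxyphenoxy]-1-[3-methoxy-4,5-bis(methoxymethoxy)phenyl]propane-1,3-diol | COc1cc([C@@H](O)[C@H](Oc2c(Br)cc(C3OCCO3)cc2OC)CO)cc(OCOC)c1OCOC | intermediate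
11 | (1R,2R)-2-[2-bromo-4-(1,3-dioxolan-2-yl)-6-methoxyphenoxy]-1-[3-methoxy-4,5-bis(methoxymethoxy)phenyl]-3-[(triisopropylsilyl)oxy]propan-1-ol | COc1cc([C@@H](O)[C@H](Oc2c(Br)cc(C3OCCO3)cc2OC)CO[Si](C(C)C)(C(C)C)C(C)C)cc(OCOC)c1OCOC | intermediate
12 | triisopropyl{[(2R,3R)-6-(1,3-dioxolan-2-yl)-8-methoxy-3-[3-methoxy-4,5-bis(methoxymethoxy)phenyl]-2,3-dihydro-1,4-benzodioxin-2-yl]methoxy}silane | COc1cc([C@H]2Oc3cc(C4OCCO4)cc(OC)c3O[C@@H]2CO[Si](C(C)C)(C(C)C)C(C)C)cc(OCOC)c1OCOC | intermediate
13 | (2R,3R)-8-methoxy-3-[3-methoxy-4,5-bis(methoxymethoxy)phenyl]-2-{[(triisopropylsilyl)oxy]methyl}-2,3-dihydro-1,4-benzodioxine-6-carbaldehyde | COc1cc([C@H]2Oc3cc(C=O)cc(OC)c3O[C@@H]2CO[Si](C(C)C)(C(C)C)C(C)C)cc(OCOC)c1OCOC | intermediate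
14 | (formylmethylene)triphenylphosphorane | O=CC=P(c1ccccc1)(c1ccccc1)c1ccccc1 | starting material
15 | (E)-3-[(2R,3R)-8-methoxy-3-[3-methoxy-4,5-bis(methoxymethoxy)phenyl]-2-{[(triisopropylsilyl)oxy]methyl}-2,3-dihydro-1,4-benzodioxin-6-yl]prop-2-enal | COc1cc([C@H]2Oc3cc(/C=C/C=O)cc(OC)c3O[C@@H]2CO[Si](C(C)C)(C(C)C)C(C)C)cc(OCOC)c1OCOC | intermediate
16 | (E)-3-[(2R,3R)-3-(3,4-dihydroxy-5-methoxyphenyl)-2-(hydroxymethyl)-8-methoxy-2,3-dihydro-1,4-benzodioxin-6-yl]prop-2-enal | COc1cc([C@H]2Oc3cc(/C=C/C=O)cc(OC)c3O[C@@H]2CO)cc(O)c1O | target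

Total step count: 10. Longest linear sequence: 9 steps (steps 2 to 10, from 5-bromovanillin); the ring-A branch is step 1 and joins at step 4.

Steps most likely to fail

Step 7. The palladium alkoxide at C7 may lose its β-hydrogen instead of undergoing reductive elimination, which would oxidise C7 and reduce the B5–Br bond. Oxidative addition at the crowded, electron-rich B5 position may also stall. The fallback keeps bromine as the position marker but makes the C7–O7 bond instead of the B5–O7 bond. It sets out from 11. Miyaura borylation (PdCl2(dppf), B2pin2, KOAc, dioxane, 80 °C) should give the B5 pinacol boronate F1, and oxidation (NaBO3·4H2O, THF/H2O, rt) the B5 phenol F2. Acid-catalysed cyclodehydration (TsOH·H2O, 10 mol%, CH2Cl2, 4 Å sieves, 0 °C) should then ionise C7 to the benzylic cation stabilised by ring A, which O7 traps under thermodynamic control in favour of the trans ring, with C8 fixed throughout. The fallback comes back to the route at 12.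

Step 4. Facial selectivity may erode with the bulky 2,6-disubstituted aryloxy enolate, or the boron triflate may open the dioxolane. The fallback builds the two centres by epoxidation and inversion instead of an aldol reaction. It sets out from 2 and uses phenol 4.
- Horner–Wadsworth–Emmons olefination of 2 with triethyl phosphonoacetate (NaH, THF, 0 °C) should give the ethyl E-cinnamate F3, and DIBAL-H (CH2Cl2, −78 °C) the E-cinnamyl alcohol F4.
- Sharpless epoxidation (Ti(OiPr)4, L-(+)-diisopropyl tartrate, tBuOOH, 4 Å sieves, CH2Cl2, −20 °C) should give the (2S,3S)-epoxy alcohol F5. It would be opened in the same flask at C7, with inversion, by benzoic acid and Ti(OiPr)4 to the (7R,8S) 7-benzoate 8,9-diol F6.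
- TIPSCl/imidazole should give the O9 silyl ether F7.
- Mitsunobu coupling of F7 with phenol 4 (PPh3, DIAD, toluene, 0 °C to rt) should invert C8 and give the (7R,8R) aryl ether benzoate F8.
- K2CO3/MeOH removes the benzoate, and the fallback comes back to the route at 11.

Step 9. The ylide may react a second time with the product enal and extend the chain beyond two carbons, and the electron-rich aldehyde may convert slowly. The fallback replaces the one-step homologation by olefination to the ester and a change of oxidation state. It sets out from 13. Horner–Wadsworth–Emmons reaction with triethyl phosphonoacetate (NaH, THF, 0 °C) should give the ethyl E-acrylate F9, DIBAL-H (CH2Cl2, −78 °C) the E-allylic alcohol F10, and MnO2 (CH2Cl2, rt) the enal. The fallback comes back to the route at 15.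

Further compounds
F1 | step 7 | (1R,2R)-2-[4-(1,3-dioxolan-2-yl)-2-methoxy-6-(4,4,5,5-tetramethyl-1,3,2-dioxaborolan-2-yl)phenoxy]-1-[3-methoxy-4,5-bis(methoxymethoxy)phenyl]-3-[(triisopropylsilyl)oxy]propan-1-ol | COc1cc([C@@H](O)[C@H](Oc2c(B3OC(C)(C)C(C)(C)O3)cc(C3OCCO3)cc2OC)CO[Si](C(C)C)(C(C)C)C(C)C)cc(OCOC)c1OCOC
F2 | step 7 | 5-(1,3-dioxolan-2-yl)-2-{[(1R,2R)-1-hydroxy-1-[3-methoxy-4,5-bis(methoxymethoxy)phenyl]-3-[(triisopropylsilyl)oxy]propan-2-yl]oxy}-3-methoxyphenol | COc1cc([C@@H](O)[C@H](Oc2c(O)cc(C3OCCO3)cc2OC)CO[Si](C(C)C)(C(C)C)C(C)C)cc(OCOC)c1OCOC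
F3 | step 4 | ethyl (E)-3-[3-methoxy-4,5-bis(methoxymethoxy)phenyl]prop-2-enoate | CCOC(=O)/C=C/c1cc(OC)c(OCOC)c(OCOC)c1
F4 | step 4 | (E)-3-[3-methoxy-4,5-bis(methoxymethoxy)phenyl]prop-2-en-1-ol | OC/C=C/c1cc(OC)c(OCOC)c(OCOC)c1
F5 | step 4 | {(2S,3S)-3-[3-methoxy-4,5-bis(methoxymethoxy)phenyl]oxiran-2-yl}methanol | OC[C@@H]1O[C@H]1c1cc(OC)c(OCOC)c(OCOC)c1
F6 | step 4 | (1R,2S)-2,3-dihydroxy-1-[3-methoxy-4,5-bis(methoxymethoxy)phenyl]propyl benzoate | COc1cc([C@@H](OC(=O)c2ccccc2)[C@@H](O)CO)cc(OCOC)c1OCOC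
F7 | step 4 | (1R,2S)-2-hydroxy-1-[3-methoxy-4,5-bis(methoxymethoxy)phenyl]-3-[(triisopropylsilyl)oxy]propyl benzoate | COc1cc([C@@H](OC(=O)c2ccccc2)[C@@H](O)CO[Si](C(C)C)(C(C)C)C(C)C)cc(OCOC)c1OCOC
F8 | step 4 | (1R,2R)-2-[2-bromo-4-(1,3-dioxolan-2-yl)-6-methoxyphenoxy]-1-[3-methoxy-4,5-bis(methoxymethoxy)phenyl]-3-[(triisopropylsilyl)oxy]propyl benzoate | COc1cc([C@@H](OC(=O)c2ccccc2)[C@H](Oc2c(Br)cc(C3OCCO3)cc2OC)CO[Si](C(C)C)(C(C)C)C(C)C)cc(OCOC)c1OCOC
F9 | step 9 | ethyl (E)-3-[(2R,3R)-8-methoxy-3-[3-methoxy-4,5-bis(methoxymethoxy)phenyl]-2-{[(triisopropylsilyl)oxy]methyl}-2,3-dihydro-1,4-benzodioxin-6-yl]prop-2-enoate | COc1cc([C@H]2Oc3cc(/C=C/C(=O)OCC)cc(OC)c3O[C@@H]2CO[Si](C(C)C)(C(C)C)C(C)C)cc(OCOC)c1OCOC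
F10 | step 9 | (E)-3-[(2R,3R)-8-methoxy-3-[3-methoxy-4,5-bis(methoxymethoxy)phenyl]-2-{[(triisopropylsilyl)oxy]methyl}-2,3-dihydro-1,4-benzodioxin-6-yl]prop-2-en-1-ol | COc1cc([C@H]2Oc3cc(/C=C/CO)cc(OC)c3O[C@@H]2CO[Si](C(C)C)(C(C)C)C(C)C)cc(OCOC)c1OCOC
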